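**Retrosynthetic overview** (daucane numbering: C1 = ring-fusion C–CH3, C2/C3 = cyclopentane CH2, C4 = C(iPr)–O, C5 = ring-fusion CH, C6 = CHOH, C7 = CH2, C8 = C(CH3)–O, C9 = epoxide CH, C10 = CH2; β = face of the C1 methyl)
1. The aroyl group on the tertiary O4 and the 6α-carbinol are removed together to a β-hydroxy ketone (Evans–Tishchenko); the 8α,9α-epoxide goes back to the C8=C9 alkene (hydroxyl-directed epoxidation).
2. The cycloheptene is cut at C6–C7 and C8–C9 in an anionic (5+2) annulation: C7–C8(CH3) is an isopropenylphosphonium salt, C6 a nitronate carbon (masked carbonyl), C9 an aldehyde carbon.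
3. Enabling feature: in the seven-membered ring C5–C6–C7–C8–C9–C10–C1 the oxygen-bearing C6 and C9 flank the unit C7H2–C8(CH3), and the two arms (C6 on C5, C10–C9 on C1) are trans on the cyclopentane, so they cannot close on each other and must take up the two-carbon unit.
4. The cyclopentane triad C4/C5/C1 comes from a silicon-tethered radical cyclisation–allylation of a tertiary cyclopentenol, the ring-contraction product of (S)-terpinen-4-ol.
5. Ring order: cyclopentane (from the terpene cyclohexene), then cycloheptene (key step), then oxirane.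

Key step: step 10

Assumption (chemistry): (S)-(+)-terpinen-4-ol is used as the single enantiomer and its carbinol carbon becomes C4 unchanged; the nitro-bearing C6 of 14–16 is carried as a mixture because step 11 makes it trigonal.

**Step 1**
Reactants: 1 (S)-(+)-terpinen-4-ol
Product: 3 (5R)-5-hydroxy-2-methyl-5-(propan-2-yl)cyclopent-1-ene-1-carbaldehyde, via keto aldehyde 2 (not isolated)
Conditions: O3, CH2Cl2/MeOH, −78 °C; Me2S, −78 °C to rt; then piperidine (cat.), AcOH (cat.), benzene, 60 °C
Reagents that add atoms: ozone, O=[O+][O-]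
Why: Ozonolysis cleaves the only alkene to the 1,6-keto aldehyde 2, and piperidinium acetate should then close the five-membered ring by enamine aldol condensation of the aldehyde α-carbon onto the methyl ketone (ozonolysis followed by intramolecular aldol condensation, as known for limonene); the carbinol stereocentre is not involved.

**Step 2**
Reactants: 3 (5R)-5-hydroxy-2-methyl-5-(propan-2-yl)cyclopent-1-ene-1-carbaldehyde
Product: 4 (1R)-3-methyl-1-(propan-2-yl)cyclopent-2-en-1-ol
Conditions: [Ir(cod)Cl]2 (cat.), PPh3 (cat.), 1,4-dioxane, reflux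
Reagents that add atoms: none
Why: Iridium-catalysed decarbonylation of the enal (Tsuji–Wilkinson type: formyl C–H oxidative addition, CO de-insertion, C–H reductive elimination) should remove the formyl group that drove the ring contraction and leave the C5=C1 alkene and the tertiary carbinol unchanged.

**Step 3**
Reactants: 4 (1R)-3-methyl-1-(propan-2-yl)cyclopent-2-en-1-ol
Product: 5 (R)-(bromomethyl)dimethyl{[3-methyl-1-(propan-2-yl)cyclopent-2-en-1-yl]oxy}silane
Conditions: BrCH2SiMe2Cl, Et3N, DMAP (cat.), CH2Cl2, 0 °C to rt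
Reagents that add atoms: (bromomethyl)chlorodimethylsilane, C[Si](C)(Cl)CBr
Why: DMAP-catalysed O-silylation of the tertiary alcohol installs the radical tether (first stage of the Nishiyama–Stork sequence); no stereocentre is touched.

**Step 4**
Reactants: 5 (R)-(bromomethyl)dimethyl{[3-methyl-1-(propan-2-yl)cyclopent-2-en-1-yl]oxy}silane
Product: 6 cis-fused 2,2,4-trimethyl-6a-(propan-2-yl)-4-(prop-2-en-1-yl)hexahydro-2H-cyclopenta[d][1,2]oxasilole (allyl trans to the ring CH2Si and CH3 cis to it)
Conditions: CH2=CHCH2SnBu3 (excess), AIBN (cat.), benzene (dilute), 80 °C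
Reagents that add atoms: allyltributylstannane, C=CC[Sn](CCCC)(CCCC)CCCC
Why: Bromine abstraction gives an α-silyl radical that cyclises 5-exo-trig onto C5 (Nishiyama–Stork silicon-tethered radical cyclisation), which can only place C6 cis to O4, and the tertiary C1 radical should then be trapped by the allylstannane (Keck allylation) on the convex face, anti to the new C5–C6 bond, so that allyl is trans to C6 and the methyl group cis.

**Step 5**
Reactants: 6 the bicyclic siloxane
Product: 7 (1R,2S,3R)-2-(hydroxymethyl)-3-methyl-1-(propan-2-yl)-3-(prop-2-en-1-yl)cyclopentan-1-ol (OH, CH2OH and CH3 on one face)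
Conditions: H2O2 (30% aq.), KHCO3, THF/MeOH, 50 °C
Reagents that add atoms: hydrogen peroxide, OO
Why: Tamao–Fleming oxidation converts the C–Si bond into C–OH with retention and frees the tertiary alcohol, and the terminal alkene is inert to basic peroxide in the absence of a nitrile.

**Step 6**
Reactants: 7 the 1,3-diol
Product: 8 (1R,2R,3R)-2-(iodomethyl)-3-methyl-1-(propan-2-yl)-3-(prop-2-en-1-yl)cyclopentan-1-ol
Conditions: I2, PPh3, imidazole, CH2Cl2, 0 °C
Reagents that add atoms: iodine, II
Why: Appel-type iodination converts only the primary alcohol, because the hindered tertiary carbinol does not form the alkoxyphosphonium ion.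

**Step 7**
Reactants: 8 the primary iodide
Product: 9 (1R,2S,3R)-3-methyl-2-(nitromethyl)-1-(propan-2-yl)-3-(prop-2-en-1-yl)cyclopentan-1-ol
Conditions: AgNO2, Et2O, 0 °C to rt, dark
Reagents that add atoms: silver nitrite, [Ag+].[O-]N=O
Why: Victor Meyer reaction: silver-assisted SN2 displacement of the primary iodide by nitrite through nitrogen should give the primary nitroalkane, and the stereocentres are not at the reacting CH2.

**Step 8**
Reactants: 9 the nitro alkene
Product: 10 2-[(1R,2S,3R)-3-hydroxy-1-methyl-2-(nitromethyl)-3-(propan-2-yl)cyclopentyl]acetaldehyde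
Conditions: O3, CH2Cl2, −78 °C; Me2S, −78 °C to rt
Reagents that add atoms: ozone, O=[O+][O-]
Why: Ozonolysis with reductive work-up turns the allyl group into the CH2CHO arm; the nitroalkane and the tertiary alcohol are inert to ozone at −78 °C, and the trans disposition of the arms prevents lactol or nitro-aldol closure.

**Step 9**
Reactants: 11 2-bromopropene; 12 triphenylphosphine
Product: 13 triphenyl(prop-1-en-2-yl)phosphonium bromide
Conditions: Pd(OAc)2 (cat.), toluene, 100 °C, sealed tube
Reagents that add atoms: none
Why: Palladium-catalysed C–P coupling of a vinyl bromide with PPh3 (oxidative addition to zerovalent palladium formed in situ, then C–P reductive elimination) should give the vinylphosphonium salt.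

**Step 10**
Reactants: 10 the nitro aldehyde; 13 triphenyl(prop-1-en-2-yl)phosphonium bromide
Product: 15 4β-hydroxy-6-nitrodauc-8-ene (trans-fused; C6 epimers), via phosphorane 14 (not isolated)
Conditions: KN(SiMe3)2 (1 equiv), THF/DMF, −78 °C; 13, −78 to 0 °C; then KN(SiMe3)2 (1 equiv, slow addition), high dilution, 0 to 40 °C
Reagents that add atoms: none
Why: Proposed new method: the potassium nitronate of 10 adds through carbon to the CH2 terminus of 13 to give phosphorane 14, whose methyl-bearing ylide carbon then olefinates the side-chain aldehyde in an intramolecular Wittig reaction with loss of Ph3P=O, so that C6–C7 and C8=C9 form in one operation. The closest known reaction type is the Schweizer annulation (conjugate addition of a stabilised carbanion to a vinylphosphonium salt, then intramolecular Wittig olefination), established for enolate and malonate donors and five- and six-membered rings but not for nitronate donors or a cycloheptene. The seven-membered ring closes by 7-exo-trig attack of the ylide carbon C8 on the C9 carbonyl, and the ring enforces the Z geometry of the trisubstituted alkene. The only new stereocentre is the nitro-bearing C6, which is uncontrolled and need not be controlled because step 11 makes it trigonal; C1, C4 and C5 are not acidic and are untouched. The step needs C- rather than O-alkylation of the nitronate (soft acceptor, O-adducts revert), attack at CH2 only (fixed by the reagent) and ring closure rather than Henry reaction or oligomerisation. The trans arms would give a strained trans-fused bicyclo[3.3.0]octane that reverts, dilution suppresses oligomers, the phosphonium group cannot be displaced by the nitronate, and the second equivalent of base returns any proton-quenched salt to the ylide, so olefination is the only irreversible exit.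

**Step 11**
Reactants: 15 4β-hydroxy-6-nitrodauc-8-ene
Product: 17 4β-hydroxydauc-8-en-6-one, via sodium nitronate 16 (not isolated)
Conditions: NaOCH3, MeOH, 0 °C; then aq. TiCl3, NH4OAc (pH 5–6), 0 °C to rt
Reagents that add atoms: water, O
Why: Nef reaction in the McMurry variant: trivalent titanium reduces the nitronate to the imine, which hydrolyses in the buffer to the ketone under conditions that should neither move the β,γ-alkene into conjugation nor cause retro-aldol cleavage or epimerisation at C5.

**Step 12**
Reactants: 17 4β-hydroxydauc-8-en-6-one; 18 4-(benzyloxy)benzaldehyde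
Product: 19 4β-[4-(benzyloxy)benzoyloxy]dauc-8-en-6α-ol
Conditions: SmI2 (0.3 equiv), 18 (5 equiv), THF, −10 °C
Reagents that add atoms: none
Why: Evans–Tishchenko reaction: the trivalent samarium species formed from SmI2 and the aldehyde binds the ketone and the hemiacetal of the tertiary hydroxyl, and hydride passes within a six-membered transition state to the β face of C6 (the face of O4), which should set the 6α-carbinol (1,3-anti) and leave the aroyl group on the tertiary oxygen in the same step.

**Step 13**
Reactants: 19 4β-[4-(benzyloxy)benzoyloxy]dauc-8-en-6α-ol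
Product: 20 4β-[4-(benzyloxy)benzoyloxy]-8α,9α-epoxydaucan-6α-ol
Conditions: VO(acac)2 (cat.), (CH3)3COOH, CH2Cl2, 0 °C to rt
Reagents that add atoms: tert-butyl hydroperoxide, CC(C)(C)OO
Why: Hydroxyl-directed epoxidation of the homoallylic alcohol should deliver oxygen to C8=C9 from the face of the 6α-hydroxyl, which is also the face away from the axial C1 methyl group, giving the 8α,9α-epoxide.

**Step 14**
Reactants: 20 the benzyl-protected epoxide
Product: 21 CNP0264773.1, 4β-(4-hydroxybenzoyloxy)-8α,9α-epoxydaucan-6α-ol (1R,4R,5S,6S,8R,9S in daucane numbering)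
Conditions: H2 (1 atm), Pd/C, EtOAc, rt
Reagents that add atoms: none
Why: Neutral hydrogenolysis of the benzyl aryl ether should free the phenol without opening the trisubstituted epoxide or moving the ester.

**Compound list**
1 | (S)-(+)-terpinen-4-ol, (1S)-4-methyl-1-(propan-2-yl)cyclohex-3-en-1-ol | CC(C)[C@]1(O)CCC(C)=CC1 | starting material
2 | keto aldehyde, (3S)-3-hydroxy-6-oxo-3-(propan-2-yl)heptanal | CC(C)[C@@](O)(CC=O)CCC(C)=O | intermediate
3 | (5R)-5-hydroxy-2-methyl-5-(propan-2-yl)cyclopent-1-ene-1-carbaldehyde | CC(C)[C@]1(O)CCC(C)=C1C=O | intermediate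
4 | (1R)-3-methyl-1-(propan-2-yl)cyclopent-2-en-1-ol | CC(C)[C@]1(O)CCC(C)=C1 | intermediate
5 | (R)-(bromomethyl)dimethyl{[3-methyl-1-(propan-2-yl)cyclopent-2-en-1-yl]oxy}silane | CC(C)[C@]1(O[Si](C)(C)CBr)CCC(C)=C1 | intermediate
6 | cis-fused 2,2,4-trimethyl-6a-(propan-2-yl)-4-(prop-2-en-1-yl)hexahydro-2H-cyclopenta[d][1,2]oxasilole, allyl trans to CH2Si | CC(C)[C@]12CC[C@](C)(CC=C)[C@H]1C[Si](C)(C)O2 | intermediate
7 | (1R,2S,3R)-2-(hydroxymethyl)-3-methyl-1-(propan-2-yl)-3-(prop-2-en-1-yl)cyclopentan-1-ol | CC(C)[C@]1(O)CC[C@](C)(CC=C)[C@H]1CO | intermediate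
8 | (1R,2R,3R)-2-(iodomethyl)-3-methyl-1-(propan-2-yl)-3-(prop-2-en-1-yl)cyclopentan-1-ol | CC(C)[C@]1(O)CC[C@](C)(CC=C)[C@H]1CI | intermediate
9 | (1R,2S,3R)-3-methyl-2-(nitromethyl)-1-(propan-2-yl)-3-(prop-2-en-1-yl)cyclopentan-1-ol | CC(C)[C@]1(O)CC[C@](C)(CC=C)[C@H]1C[N+](=O)[O-] | intermediate
10 | 2-[(1R,2S,3R)-3-hydroxy-1-methyl-2-(nitromethyl)-3-(propan-2-yl)cyclopentyl]acetaldehyde | CC(C)[C@]1(O)CC[C@](C)(CC=O)[C@H]1C[N+](=O)[O-] | intermediate
11 | 2-bromopropene | C=C(C)Br | starting material
12 | triphenylphosphine | c1ccc(cc1)P(c1ccccc1)c1ccccc1 | starting material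
13 | triphenyl(prop-1-en-2-yl)phosphonium bromide | C=C(C)[P+](c1ccccc1)(c1ccccc1)c1ccccc1.[Br-] | intermediate
14 | phosphorane from conjugate addition of the nitronate of 10 to 13 (C6 epimers) | CC(C)[C@]1(O)CC[C@](C)(CC=O)[C@H]1C(CC(C)=P(c1ccccc1)(c1ccccc1)c1ccccc1)[N+](=O)[O-] | intermediate
15 | 4β-hydroxy-6-nitrodauc-8-ene, trans-fused (5α-H, C1 methyl β), C6 epimers | CC(C)[C@]1(O)CC[C@]2(C)CC=C(C)CC([N+](=O)[O-])[C@H]21 | intermediate
16 | sodium nitronate of 15 | CC(C)[C@]1(O)CC[C@]2(C)CC=C(C)CC(=[N+]([O-])[O-])[C@H]21.[Na+] | intermediate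
17 | 4β-hydroxydauc-8-en-6-one | CC(C)[C@]1(O)CC[C@]2(C)CC=C(C)CC(=O)[C@H]21 | intermediate
18 | 4-(benzyloxy)benzaldehyde | O=Cc1ccc(OCc2ccccc2)cc1 | starting material
19 | 4β-[4-(benzyloxy)benzoyloxy]dauc-8-en-6α-ol | CC(C)[C@]1(OC(=O)c2ccc(OCc3ccccc3)cc2)CC[C@]2(C)CC=C(C)C[C@H](O)[C@H]21 | intermediate
20 | 4β-[4-(benzyloxy)benzoyloxy]-8α,9α-epoxydaucan-6α-ol | CC(C)[C@]1(OC(=O)c2ccc(OCc3ccccc3)cc2)CC[C@]2(C)C[C@@H]3O[C@]3(C)C[C@H](O)[C@H]21 | intermediate
21 | CNP0264773.1, 4β-(4-hydroxybenzoyloxy)-8α,9α-epoxydaucan-6α-ol | CC(C)[C@]1(OC(=O)c2ccc(O)cc2)CC[C@]2(C)C[C@@H]3O[C@]3(C)C[C@H](O)[C@H]21 | target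

**Step count**
Total step count: 14. Longest linear sequence: 13 steps (steps 1–8 and 10–14, from 1).

**Steps most likely to fail**

Step 10 (key step). The nitronate may add sluggishly or twice, or the ylide may be lost to proton transfer and intermolecular olefination before the seven-membered ring closes. The fallback makes the two bonds one after the other by known reactions and sets out from diol 7. Oxidation of the primary alcohol (PhI(OAc)2, TEMPO cat., CH2Cl2) should give the hydroxy aldehyde 2-hydroxy-5-methyl-2-(propan-2-yl)-5-(prop-2-en-1-yl)cyclopentane-1-carbaldehyde F1. Addition of 2-methylallylmagnesium chloride (THF, −78 °C) forms C6–C7 and gives the homoallylic alcohol F2 as C6 epimers. Ring-closing metathesis with the second-generation Grubbs catalyst (CH2Cl2, 40 °C) forms C8=C9 and gives dauc-8-ene-4β,6-diol F3. Dess–Martin oxidation of F3 gives ketone 17, where the route is rejoined before step 12.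

Step 12. The hindered tertiary hydroxyl may not form the hemiacetal, so hydride transfer would be slow and retro-aldol opening, epimerisation at C5 or acyl transfer to O6 could compete. The fallback sets out from ketone 17. Hydroxyl-directed reduction with Me4NBH(OAc)3 (MeCN/AcOH, −20 °C; Evans–Saksena, hydride delivered from O4) should give dauc-8-ene-4β,6α-diol F4. Et3SiCl/imidazole protects the secondary hydroxyl to give the 6-O-triethylsilyl ether F5. Deprotonation of the tertiary alcohol with KN(SiMe3)2 and acylation with 4-(benzyloxy)benzoyl chloride gives the 4-O-aroyl 6-O-silyl compound F6. HF·pyridine (THF, 0 °C) removes the silyl group and returns to 19.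

Step 7. Substitution at the β-branched CH2–I may be slow, nitrite may attack through oxygen to give the nitrite ester, or the tertiary hydroxyl may close an oxetane. The fallback sets out from iodide 8 and builds the nitro group by N-oxidation instead. NaN3 (DMF, 60 °C) should give the azide (1R,2S,3R)-2-(azidomethyl)-3-methyl-1-(propan-2-yl)-3-(prop-2-en-1-yl)cyclopentan-1-ol F7. Staudinger reduction (PPh3, THF/H2O) gives the primary amine F8. Oxidation of F8 with (CH3)3COOH and catalytic Zr(OC(CH3)3)4 (CH2Cl2, molecular sieves) returns to nitro compound 9 without touching the terminal alkene.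

**Further compounds**
F1 | step 10 | 2-hydroxy-5-methyl-2-(propan-2-yl)-5-(prop-2-en-1-yl)cyclopentane-1-carbaldehyde (configuration as in 7) | CC(C)[C@]1(O)CC[C@](C)(CC=C)[C@H]1C=O
F2 | step 10 | 2-(1-hydroxy-3-methylbut-3-en-1-yl)-3-methyl-1-(propan-2-yl)-3-(prop-2-en-1-yl)cyclopentan-1-ol (C6 epimers) | CC(C)[C@]1(O)CC[C@](C)(CC=C)[C@H]1C(O)CC(C)=C
F3 | step 10 | dauc-8-ene-4β,6-diol (C6 epimers) | CC(C)[C@]1(O)CC[C@]2(C)CC=C(C)CC(O)[C@H]21
F4 | step 12 | dauc-8-ene-4β,6α-diol | CC(C)[C@]1(O)CC[C@]2(C)CC=C(C)C[C@H](O)[C@H]21
F5 | step 12 | 6α-(triethylsilyloxy)dauc-8-en-4β-ol | CC(C)[C@]1(O)CC[C@]2(C)CC=C(C)C[C@H](O[Si](CC)(CC)CC)[C@H]21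
F6 | step 12 | 4β-[4-(benzyloxy)benzoyloxy]-6α-(triethylsilyloxy)dauc-8-ene | CC(C)[C@]1(OC(=O)c2ccc(OCc3ccccc3)cc2)CC[C@]2(C)CC=C(C)C[C@H](O[Si](CC)(CC)CC)[C@H]21
F7 | step 7 | (1R,2S,3R)-2-(azidomethyl)-3-methyl-1-(propan-2-yl)-3-(prop-2-en-1-yl)cyclopentan-1-ol | CC(C)[C@]1(O)CC[C@](C)(CC=C)[C@H]1CN=[N+]=[N-]
F8 | step 7 | 2-(aminomethyl)-3-methyl-1-(propan-2-yl)-3-(prop-2-en-1-yl)cyclopentan-1-ol (configuration as in 7) | CC(C)[C@]1(O)CC[C@](C)(CC=C)[C@H]1CN
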